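A percentage of the substrate charged is a poor measure of speed, because the same amount of target counts for less in a larger charge. The autumn run reaches 28.9 % at 12.0 min and the dawn run 12.8 %, yet multiplying each by its charge gives 1.01 mM/min and 1.07 mM/min. So a charge larger by a factor of 2.38 changes the rate by a factor of 1.06. Their mean, the absolute turnover rate, target formed per minute in concentration, 1.04 mM/min, is the quantity to carry.

| flask | substrate | partner | free catalyst | remark | time |
|---|---|---|---|---|---|
| autumn | 0.042 M | 0.055 M | 95 µM | run made earlier |  |
| dawn | 0.10 M | 0.055 M | 95 µM | run made earlier |  |
| beta | 0.050 M | 0.0550 M | 95 µM |  | 25 min |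
| eta | 0.15 M | 0.0550 M | 95 µM |  | 25 min |

| run | time / min | target / % | substrate / % |
|---|---|---|---|
| autumn | 1.00 | 2.0 | 97.0 |
| autumn | 2.00 | 5.2 | 95.6 |
| autumn | 4.00 | 10.1 | 89.6 |
| autumn | 6.00 | 14.8 | 84.6 |
| autumn | 12.0 | 28.9 | 71.7 |
| dawn | 1.00 | 1.7 | 98.4 |
| dawn | 2.00 | 2.0 | 98.4 |
| dawn | 4.00 | 6.0 | 94.7 |
| dawn | 6.00 | 6.4 | 93.0 |
| dawn | 12.0 | 12.8 | 86.5 |

(each reading ± 0.5 percentage points)

* which of the two ends with the higher amount of target, in percent of the substrate charged ("neither" if they lie within 2 percentage points) (beta / eta / neither)
* target at the end, in percent of the substrate charged, beta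
* target at the end, in percent of the substrate charged, eta



Two extreme flasks can be solved in the head. If the rate stays at the carried value, the reaction is zero order in substrate, and the percentage at the end is that rate times the time over the charge: 52.0 % for beta and 17.3 % for eta. If the rate instead follows [substrate], the percentage curve does not depend on the charge, and the autumn curve carried to 25 min gives 50.9 % in both. For beta the two extremes nearly coincide. For eta they lie far apart, but the dawn run already sits at the constant-rate end, so eta belongs near its lower value. Constant turnover over 25 min amounts to 0.0260 M, less than beta's charge of 0.050 M, so on this reckoning beta keeps substrate to the end. The reckoning here therefore commits to the constant-rate values.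

The forecast names beta, with 49 % for beta and 17 % for eta, and it lowers beta with the remark: “Partner depletion or lower substrate could slow this somewhat, so I shade down”.

The flask gives 46.0 % for beta and 16.9 % for eta.

    partner + free catalyst → catalyst intermediate A (k = 5.56 /M/s)
    catalyst intermediate A ⇌ catalyst intermediate B (K = 0.755, k = 1.97 /s)
    substrate + catalyst intermediate B → catalyst intermediate C (k = 65.5 /M/s)
    catalyst intermediate C → free catalyst + target (k = 2.05 /s)

Eta turns over 1.01 mM/min on average, close to the carried rate. The larger charge of substrate is the main reason for its low percentage: at beta's charge the same flask gives 46.0 % instead of 16.9 %. For a neighbour flask, the same as eta but with 0.26 M of substrate, the carried rate gives 10.00 %, and that flask ends at 9.88 %.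

All runs were computed on assumed constants; noise was put on by code.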